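- Time separates two limits. With instant exchange the two substrates stay equal and the ratio of the products holds still; without exchange the substrate consumed faster falls behind and that ratio sinks.

| setting | north-east | east | north-west | flask |
|---|---|---|---|---|
| left-handed substrate | 0.070 M | 0.28 M | 0.14 M | 0.14 M |
| right-handed substrate | 0.070 M | 0.28 M | 0.14 M | 0.14 M |
| solid reagent | 0.308 M | 0.308 M | 0.308 M | 0.308 M |
| racemization catalyst | 3.5 mM | 3.5 mM | 3.5 mM | 3.5 mM |
| precatalyst | 14 mM | 14 mM | 21 mM | 14 mM |
| remark | run made earlier | run made earlier | run made earlier |  |
| time |  |  |  | 12 h |

| run | time / h | left-handed product / % | right-handed product / % |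
|---|---|---|---|
| north-east | 0.667 | 0 | 0 |
| north-east | 2.00 | 5.5 | 1.6 |
| north-east | 3.00 | 8.0 | 3.1 |
| north-east | 5.00 | 14.3 | 6.7 |
| north-east | 8.00 | 19.3 | 7.6 |
| north-east | 10.0 | 22.7 | 12.7 |
| north-east | 12.0 | 27.4 | 12.7 |
| east | 0.667 | 0.5 | 0.4 |
| east | 2.00 | 0.8 | 0.5 |
| east | 3.00 | 4.3 | 1.0 |
| east | 5.00 | 7.2 | 2.4 |
| east | 8.00 | 10.0 | 5.7 |
| east | 10.0 | 13.0 | 3.9 |
| east | 12.0 | 14.7 | 7.3 |
| north-west | 1.00 | 3.4 | 0 |
| north-west | 2.00 | 4.8 | 1.1 |
| north-west | 3.00 | 7.8 | 2.5 |
| north-west | 6.00 | 14.5 | 5.9 |
| north-west | 12.0 | 25.3 | 12.2 |

(standard deviation of a reading: 1 percentage point)

- free catalyst is single-handed; left-handed substrate and right-handed substrate are mirror images of each other, charged as a racemate, each of them at the stated concentration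
- as a solid, counted per litre of solution: solid reagent
- the numbers in the tables scatter by 1 percentage point (one standard deviation)
- at the start none of the solid reagent is in solution
- an excess is below zero if the other one leads

* left-handed product and right-handed product together, in percent of the left-handed substrate and right-handed substrate charged together, at 12 h
* excess of left-handed product over right-handed product in the product at 12 h
* whether the exchange between left-handed substrate and right-handed substrate keeps pace with the reaction: how far the product's excess at 12 h gets from its value without exchange to its value with instant exchange (above 80% keeps pace, below 20% hardly takes part, else lags behind)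

- The readings fold into one dimensionless number: summed over the three runs at 12.0 h, left-handed product over right-handed product gives 2.09, a reading of the product ratio ρ = c(left-handed product)/c(right-handed product), which counts the left-handed product made per right-handed product.
- The excess follows as the ratio less one over the ratio plus one, so this reckoning expects 35.3% in the flask.
- One number may not be enough. The same sum at 3.00 h gives 3.05, higher than the 2.09 of the later time, which suggests a sinking ratio. But the east run's right-handed product there reads 1.0% against a scatter of 1 percentage point, so this reckoning leaves the exchange unplaced.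
- The forecast gives 31% (27% to 35%), an excess of 37% (31% to 43%) and "hardly takes part", reasoning: “So exchange seems negligible.” Its excess stands above the 35.3% reckoned here.
- The flask gives 30.7% and an excess of 36.9%, and the exchange lags behind, getting 43% of the way from the excess without exchange to that with instant exchange.

    partner + free catalyst + left-handed substrate → free catalyst + left-handed product (k = 1.20 /M²/s)
    partner + free catalyst + right-handed substrate → free catalyst + right-handed product (k = 0.510 /M²/s)
    left-handed substrate + racemization catalyst ⇌ right-handed substrate + racemization catalyst, rate k3*[racemization catalyst]*[left-handed substrate] forward; the back reaction follows from the equilibrium constant (k = 0.00750 /M/s)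
    free catalyst → spent catalyst (k = 7.70 × 10⁻⁴ /s)
    solid reagent ⇌ partner, rate k5*(cs5 - [partner]) while solid is left; crystals form when [partner] > cs5 (solubility = 0.130 M, k = 3.70 × 10⁻⁵ /s)
    precatalyst → free catalyst (k = 5.60 × 10⁻⁵ /s)

- At 5.11 h in the flask, the making of left-handed product uses left-handed substrate at 0.56 of the rate of its loss to right-handed substrate, forward step alone. The flask's ρ comes to 2.17, above the 2.09 summed from the runs and below the rate-constant ratio 2.35, the selectivity factor. In the neighbour charged with 0.056 M of precatalyst, which reaches 49.2%, ρ is 2.04, below that summed 2.09.

The numbers in the tables come from a simulation from invented constants.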